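**Remarks on the chemistry (assumptions).** Target carbons are numbered along the chain: C1 is the lactone carbonyl, C7 the lactone carbinol carbon, C8–C9–C10 the cyclopropane, C22 the terminal methyl. The SMILES is read as 7R,8R,10R,11R,14S with 12E,16Z,19Z. Compounds 2 and 14 and the pentane solution of (−)-B-allyldiisopinocampheylborane are taken as purchasable. In step 14 the vinylsilane is written with silicon on C13; the C12 regioisomer would give the same alkene.

## Analysis of the target

The target is a C22 oxylipin whose head is a saturated eight-membered lactone (oxocan-2-one; ring atoms O, C1–C7). C7 carries a trans-1,2-disubstituted cyclopropane (C8–C9–C10), and C10 carries the C11 carbinol, the 12E alkene, the C14 carbinol and the skipped 16Z,19Z diene. C7, C8, C10 and C11 form one stereochemical block in which the two carbinols flank the cyclopropane in a locally C2-symmetric way (7R,8R,10R,11R). C14 (S) is insulated from this block by the alkene and must be set on its own. The C7–O and C11–O bonds are cyclopropylcarbinylic and the 2-ene-1,4-diol is acid-labile. C18 is doubly allylic, the alkenes forbid peracids and hydrogenation once they are present, and the lactone forbids late aluminium hydride chemistry. The hard points are the saturated eight-membered lactone, which is the worst ring size for end-to-end lactonisation, and the relative configuration across the C7–C8 junction. The feature that invites the key step is the ring oxygen on C7: excising it (retro oxygen insertion into C1–C7) leaves a 2-substituted cycloheptanone in which C7 is an α-carbon. Because C10 is α to the C11 carboxyl carbon, the cyclopropane bond C8–C10 can come from a 1,3-elimination of a C8 carbinol. C7/C8 then becomes an anti-aldol pair of a seven-membered ketone.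

## Retrosynthetic reasoning

**C12=C13 and the C14 silyl ether (23 from 21).** The E alkene is taken back to the alkyne of 21 and the C14 hydroxyl to its silyl ether. This lets C11 be set on a ynone, and a ruthenium-catalysed trans-hydrosilylation/protodesilylation leaves lactone and skipped diene alone. The forward step must add the two hydrogens trans and strip both silicon groups without opening the lactone.

**C11–O stereocenter (21 from 20).** The C11 carbinol is cut back to the ketone of ynone 20. Catalyst-controlled transfer hydrogenation of alkynyl ketones reads "alkynyl versus alkyl" reliably, so C11 does not depend on the remote centers.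

**C11–C12 bond (20 from 7 and 18).** The bond between the acyl carbon C11 and the alkyne carbon C12 is cut. This divides the molecule into two halves of similar size, acid 7 (through its chloride 19) and terminal alkyne 18. No stereocenter is formed in the coupling and the lactone is not attacked by the soft copper acetylide.

**Side chain (18 from 17, 13, 15, 11, 10, 8).** The 16Z alkene is cut by a Wittig disconnection into aldehyde 13 and the ylide 16 of salt 15, which already contains the 19Z alkene. Aldehyde 13 comes from the terminal alkene of 11 through diol 12. The C14–C15 bond and the C14 configuration come from a reagent-controlled allylboration of ynal 8 that gives 10.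

**Cyclopropane bond C8–C10 (7 and 6 from 5).** The cyclopropane is opened at C8–C10, not at a bond to C9, because C10 is α to the ester carbon C11 and C8 can carry a sulfonate. The forward 3-exo-tet alkylation inverts C8 and sets C10 trans. The precursor 5 is a simple tosylate of carbinol 4.

**Ring oxygen (4 from 3), the key disconnection.** The O–C7 bond of the lactone is removed by retro oxygen insertion, which contracts the eight-membered lactone 4 to the cycloheptanone 3. This is chosen over cutting the acyl C1–O bond because it never requires closing an eight-membered ring. It also turns the lactone stereocenter C7 into an α-keto carbon that an aldol can set. The forward step must migrate C7 and not C2, with retention.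

**C7–C8 bond (3 from 1 and 2).** The remaining bond is an aldol bond between ketone 1 and aldehyde 2. The anti relationship needed in 3 is the natural outcome of enamine catalysis with a cyclic ketone, so one small catalyst sets C7 and C8 together.

## Alternatives that were turned down

**Alternative 1:** the textbook route. The lactone is cut at the acyl C1–O bond to give seco acid A1. A1 would be made by a directed Simmons–Smith cyclopropanation of an allylic alcohol and a separate asymmetric step for C7, and closed by Yamaguchi lactonisation. The side chain would be joined by a chromium-mediated vinyl addition to the C11 aldehyde. It was turned down because a saturated 7-hydroxy acid closes to the eight-membered ring at the kinetic minimum of lactonisation (entropy plus transannular strain, with oligomers competing). In addition C7, the cyclopropane and C11 each need their own controlling step, the vinyl addition gives little control at C11 next to a cyclopropane, and the protecting-group traffic roughly doubles the step count.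

**Alternative 2:** a Michael-initiated ring closure. The azaenolate of a chiral hydrazone of 1 would add to a γ-bromo enoate and close the cyclopropane in the same flask, forming C7–C8 and C9–C10 and three stereocenters at once. Hydrazone cleavage would give keto ester A2. It was turned down on mechanistic grounds. The azaenolate of a cyclic ketone is E-configured, and in the lithium-bridged closed transition state with an E-enoate the ring methylene and the bromomethyl group should end up syn. That corresponds to A2, which has the wrong relative configuration at the C7–C8 junction (its cyclopropane is the mirror image of the one needed for the given C7). The later oxygen insertion retains C7, so the error could not be repaired.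

**Alternative 3:** a biomimetic cation cascade. Ionisation of the homoallylic sulfonate A3 would let the C7=C8 alkene attack C10, and the carboxylate would trap the resulting cyclopropylcarbinyl cation at C7. This would form the cyclopropane, the C7–O bond and the lactone in one step. It was turned down because the trapping step is again an eight-membered ring closure, now competing with elimination, cyclobutyl and homoallyl capture and external nucleophiles. The configuration at C7 would depend on which face of a mobile cation is captured, and the trans geometry of the ring is not enforced by the Z alkene.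

Key step: step 2

## Route

**Step 1**
Reactants: 1 cycloheptanone; 2 tert-butyl 4-oxobutanoate
Product: 3 tert-butyl (4R)-4-hydroxy-4-[(1R)-2-oxocycloheptyl]butanoate
Conditions: D-proline (30 mol%), 1 (5 equiv), DMSO, 4 °C to rt, slow addition of 2
Reagents that add atoms: none
Why: Direct enamine aldol reaction (List–Barbas type): the E-enamine of 1 attacks the aldehyde through the hydrogen-bonded Houk–List transition state, which gives the anti aldol. D-proline should give the (7R,8R) enantiomer, the mirror image of the (2S,1'S) products known from L-proline, cyclic ketones and aliphatic aldehydes.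

**Step 2**
Reactants: 3 tert-butyl (4R)-4-hydroxy-4-[(1R)-2-oxocycloheptyl]butanoate
Product: 4 tert-butyl (4R)-4-hydroxy-4-[(2R)-8-oxooxocan-2-yl]butanoate
Conditions: mCPBA (2.5 equiv), NaHCO3, CH2Cl2, 0 °C to rt
Reagents that add atoms: 3-chloroperoxybenzoic acid, OOC(=O)c1cccc(Cl)c1
Why: Baeyer–Villiger oxidation: the peracid adds to the ketone of 3 to give the Criegee adduct, and C7, the more substituted α-carbon, migrates from C1 to oxygen antiperiplanar to the breaking O–O bond. The closest known reaction type is the peracid ring expansion of 2-alkylcycloheptanones to 8-substituted oxocan-2-ones and of aldol-derived β-hydroxy ketones to diol monoesters. No ring is closed end to end: the eight-membered lactone arises by insertion of one oxygen atom into the C1–C7 bond of the seven-membered ring, so the penalty of a medium-ring lactonisation is never paid. No new stereocenter is formed; the shift proceeds with retention, so C7 keeps the R configuration from step 1 and the epimerisable α-keto center becomes a stable C–O center. The step needs regioselectivity (C7 over the C2 methylene), which the secondary-over-primary migratory aptitude secures and the hydrogen-bonded β-hydroxyl should assist. It also needs chemoselectivity, which is given because 3 has no alkene and the tert-butyl ester is inert. The hydrogen carbonate buffer should keep the medium too weakly acidic for loss of the tert-butyl group or γ-lactonisation of the 4-hydroxy ester.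

**Step 3**
Reactants: 4 tert-butyl (4R)-4-hydroxy-4-[(2R)-8-oxooxocan-2-yl]butanoate
Product: 5 tert-butyl (4R)-4-[(4-methylbenzenesulfonyl)oxy]-4-[(2R)-8-oxooxocan-2-yl]butanoate
Conditions: TsCl, Et3N, Me3N·HCl (10 mol%), CH2Cl2, 0 °C
Reagents that add atoms: 4-methylbenzenesulfonyl chloride, Cc1ccc(cc1)S(Cl)(=O)=O
Why: O-Sulfonylation of the secondary carbinol; only the O–H bond reacts, so C8 keeps its configuration. A tosylate is chosen because it has no acidic α-hydrogen for the base of step 4.

**Step 4**
Reactants: 5 tert-butyl (4R)-4-[(4-methylbenzenesulfonyl)oxy]-4-[(2R)-8-oxooxocan-2-yl]butanoate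
Product: 6 tert-butyl (1R,2R)-2-[(2R)-8-oxooxocan-2-yl]cyclopropane-1-carboxylate
Conditions: LiN(i-Pr)2 (2.2 equiv), THF, −78 to −40 °C; AcOH quench
Reagents that add atoms: none
Why: Intramolecular enolate alkylation (3-exo-tet, 1,3-elimination): the tert-butyl ester enolate at C10 displaces the tosylate at C8 with inversion, which converts the aldol carbinol into the target configuration at C8. C10 should be set trans because the ester avoids the C7 substituent in the transition state. The second equivalent of base holds the lactone as its enolate, so it cannot act as an acyl acceptor, and it is reprotonated on quench.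

**Step 5**
Reactants: 6 tert-butyl (1R,2R)-2-[(2R)-8-oxooxocan-2-yl]cyclopropane-1-carboxylate
Product: 7 (1R,2R)-2-[(2R)-8-oxooxocan-2-yl]cyclopropane-1-carboxylic acid
Conditions: CF3CO2H/CH2Cl2 (1:4), 0 °C to rt
Reagents that add atoms: none
Why: Acidolysis of the tert-butyl ester through the tert-butyl cation. The lactone is stable to anhydrous acid, and the acceptor-substituted cyclopropane should disfavour ionisation of the C7–O bond.

**Step 6**
Reactants: 8 3-(trimethylsilyl)prop-2-ynal
Product: 10 (3S)-1-(trimethylsilyl)hex-5-en-1-yn-3-ol, via homoallylic borinate 9 (not isolated)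
Conditions: (−)-Ipc2B(allyl) (1 M in pentane), Et2O, −78 °C; then HOCH2CH2NH2, rt
Reagents that add atoms: (−)-B-allyldiisopinocampheylborane (from (+)-α-pinene), C=CCB([C@@H]1C[C@@H]2C[C@H]([C@H]1C)C2(C)C)[C@@H]1C[C@@H]2C[C@H]([C@H]1C)C2(C)C
Why: Brown allylboration through a chair transition state. This enantiomer of the reagent gives S alcohols from aldehydes whose substituent outranks allyl (as with benzaldehyde), so the ynal should give the 3S carbinol, the future C14. The amine work-up avoids hydroxide, which would cleave the alkynylsilane.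

**Step 7**
Reactants: 10 (3S)-1-(trimethylsilyl)hex-5-en-1-yn-3-ol
Product: 11 tert-butyldimethyl{[(3S)-1-(trimethylsilyl)hex-5-en-1-yn-3-yl]oxy}silane
Conditions: TBSCl, imidazole, DMF, rt
Reagents that add atoms: tert-butyldimethylsilyl chloride, CC(C)(C)[Si](C)(C)Cl
Why: Standard silylation of a secondary alcohol; the ether must survive base, ylide, palladium and ruthenium chemistry and leave with fluoride in the last step.

**Step 8**
Reactants: 11 tert-butyldimethyl{[(3S)-1-(trimethylsilyl)hex-5-en-1-yn-3-yl]oxy}silane
Product: 13 (3S)-3-[(tert-butyldimethylsilyl)oxy]-5-(trimethylsilyl)pent-4-ynal, via vicinal diol 12 (not isolated)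
Conditions: OsO4 (2 mol%), NaIO4, 2,6-lutidine, dioxane/H2O, rt
Reagents that add atoms: osmium tetroxide, O=[Os](=O)(=O)=O; sodium periodate (terminal oxidant), [Na+].[O-]I(=O)(=O)=O
Why: Lemieux–Johnson cleavage: dihydroxylation is selective for the terminal alkene over the silylated alkyne, and periodate cleaves the diol to the aldehyde. The lutidine buffer should suppress β-elimination of the silyloxy group.

**Step 9**
Reactants: 14 (3Z)-1-bromohex-3-ene
Product: 15 [(3Z)-hex-3-en-1-yl]triphenylphosphonium bromide
Conditions: PPh3, MeCN, reflux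
Reagents that add atoms: triphenylphosphine, c1ccc(cc1)P(c1ccccc1)c1ccccc1
Why: SN2 quaternisation of a primary bromide; the remote Z alkene is not involved.

**Step 10**
Reactants: 13 (3S)-3-[(tert-butyldimethylsilyl)oxy]-5-(trimethylsilyl)pent-4-ynal; 15 [(3Z)-hex-3-en-1-yl]triphenylphosphonium bromide
Product: 17 tert-butyldimethyl{[(3S,5Z,8Z)-1-(trimethylsilyl)undeca-5,8-dien-1-yn-3-yl]oxy}silane, via phosphonium ylide 16 (not isolated)
Conditions: NaN(SiMe3)2, THF, −78 to 0 °C; then 13, −78 °C to rt
Reagents that add atoms: none
Why: Wittig olefination with a non-stabilised ylide under lithium-free conditions, which should give the Z alkene (C16=C17) by kinetic oxaphosphetane formation. Low temperature limits β-elimination of the aldehyde.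

**Step 11**
Reactants: 17 tert-butyldimethyl{[(3S,5Z,8Z)-1-(trimethylsilyl)undeca-5,8-dien-1-yn-3-yl]oxy}silane
Product: 18 tert-butyldimethyl{[(3S,5Z,8Z)-undeca-5,8-dien-1-yn-3-yl]oxy}silane
Conditions: K2CO3, MeOH, rt
Reagents that add atoms: none
Why: Methanolysis of the C(sp)–Si bond; the silyl ether and the skipped diene are stable to carbonate in methanol.

**Step 12**
Reactants: 7 (1R,2R)-2-[(2R)-8-oxooxocan-2-yl]cyclopropane-1-carboxylic acid; 18 tert-butyldimethyl{[(3S,5Z,8Z)-undeca-5,8-dien-1-yn-3-yl]oxy}silane
Product: 20 (8R)-8-[(1R,2R)-2-[(4S,6Z,9Z)-4-[(tert-butyldimethylsilyl)oxy]dodeca-6,9-dien-2-ynoyl]cyclopropyl]oxocan-2-one, via acid chloride 19 (not isolated)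
Conditions: (COCl)2, DMF (cat.), CH2Cl2, 0 °C to rt, evaporate; then 18, PdCl2(PPh3)2 (2 mol%), CuI (4 mol%), Et3N, THF, rt
Reagents that add atoms: none
Why: Acyl Sonogashira coupling: the acyl chloride adds oxidatively to zerovalent palladium formed in situ and couples with the copper acetylide of 18. The acetylide is too soft to open the lactone, and the cyclopropyl α-hydrogen does not epimerise under triethylamine.

**Step 13**
Reactants: 20 (8R)-8-[(1R,2R)-2-[(4S,6Z,9Z)-4-[(tert-butyldimethylsilyl)oxy]dodeca-6,9-dien-2-ynoyl]cyclopropyl]oxocan-2-one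
Product: 21 (8R)-8-[(1R,2R)-2-[(1S,4S,6Z,9Z)-4-[(tert-butyldimethylsilyl)oxy]-1-hydroxydodeca-6,9-dien-2-yn-1-yl]cyclopropyl]oxocan-2-one
Conditions: Ru[(S,S)-TsNCHPhCHPhNH](p-cymene) (3 mol%), i-PrOH, rt
Reagents that add atoms: none
Why: Noyori asymmetric transfer hydrogenation of an alkynyl ketone by the divalent ruthenium amido complex (outer-sphere hydride and proton transfer). The (S,S) catalyst gives S propargylic alcohols when the alkynyl group outranks the alkyl group, so C11 should come out 1S here, which becomes 11R once the alkyne is an alkene.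

**Step 14**
Reactants: 21 (8R)-8-[(1R,2R)-2-[(1S,4S,6Z,9Z)-4-[(tert-butyldimethylsilyl)oxy]-1-hydroxydodeca-6,9-dien-2-yn-1-yl]cyclopropyl]oxocan-2-one
Product: 23 (8R)-8-[(1R,2R)-2-[(1R,2E,4S,6Z,9Z)-1,4-dihydroxydodeca-2,6,9-trien-1-yl]cyclopropyl]oxocan-2-one, via Z-vinylsilane 22 (not isolated)
Conditions: [Cp*Ru(MeCN)3]PF6 (5 mol%), (EtO)3SiH, CH2Cl2, 0 °C to rt; then CuI, Bu4NF, THF, rt
Reagents that add atoms: none
Why: Trost trans-hydrosilylation of the alkyne followed by copper- and fluoride-mediated protodesilylation with retention, which together amount to a trans reduction to the E alkene. The cationic ruthenium catalyst prefers alkynes over the Z alkenes, and the same fluoride removes the C14 silyl ether.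

## Compound list

1 | cycloheptanone | O=C1CCCCCC1 | starting material
2 | tert-butyl 4-oxobutanoate | CC(C)(C)OC(=O)CCC=O | starting material
3 | tert-butyl (4R)-4-hydroxy-4-[(1R)-2-oxocycloheptyl]butanoate | CC(C)(C)OC(=O)CC[C@@H](O)[C@H]1CCCCCC1=O | intermediate
4 | tert-butyl (4R)-4-hydroxy-4-[(2R)-8-oxooxocan-2-yl]butanoate | CC(C)(C)OC(=O)CC[C@@H](O)[C@H]1CCCCCC(=O)O1 | intermediate
5 | tert-butyl (4R)-4-[(4-methylbenzenesulfonyl)oxy]-4-[(2R)-8-oxooxocan-2-yl]butanoate | CC(C)(C)OC(=O)CC[C@@H](OS(=O)(=O)c1ccc(C)cc1)[C@H]1CCCCCC(=O)O1 | intermediate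
6 | tert-butyl (1R,2R)-2-[(2R)-8-oxooxocan-2-yl]cyclopropane-1-carboxylate | CC(C)(C)OC(=O)[C@@H]1C[C@H]1[C@H]1CCCCCC(=O)O1 | intermediate
7 | (1R,2R)-2-[(2R)-8-oxooxocan-2-yl]cyclopropane-1-carboxylic acid | OC(=O)[C@@H]1C[C@H]1[C@H]1CCCCCC(=O)O1 | intermediate
8 | 3-(trimethylsilyl)prop-2-ynal | C[Si](C)(C)C#CC=O | starting material
9 | (3S)-1-(trimethylsilyl)hex-5-en-1-yn-3-yl diisopinocampheylborinate | C=CC[C@H](OB([C@@H]1C[C@@H]2C[C@H]([C@H]1C)C2(C)C)[C@@H]1C[C@@H]2C[C@H]([C@H]1C)C2(C)C)C#C[Si](C)(C)C | intermediate
10 | (3S)-1-(trimethylsilyl)hex-5-en-1-yn-3-ol | C=CC[C@H](O)C#C[Si](C)(C)C | intermediate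
11 | tert-butyldimethyl{[(3S)-1-(trimethylsilyl)hex-5-en-1-yn-3-yl]oxy}silane | C=CC[C@H](O[Si](C)(C)C(C)(C)C)C#C[Si](C)(C)C | intermediate
12 | (4S)-4-[(tert-butyldimethylsilyl)oxy]-6-(trimethylsilyl)hex-5-yne-1,2-diol (both C2 epimers) | OCC(O)C[C@H](O[Si](C)(C)C(C)(C)C)C#C[Si](C)(C)C | intermediate
13 | (3S)-3-[(tert-butyldimethylsilyl)oxy]-5-(trimethylsilyl)pent-4-ynal | O=CC[C@H](O[Si](C)(C)C(C)(C)C)C#C[Si](C)(C)C | intermediate
14 | (3Z)-1-bromohex-3-ene | CC/C=C\CCBr | starting material
15 | [(3Z)-hex-3-en-1-yl]triphenylphosphonium bromide | CC/C=C\CC[P+](c1ccccc1)(c1ccccc1)c1ccccc1.[Br-] | intermediate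
16 | [(3Z)-hex-3-en-1-ylidene]triphenylphosphorane | CC/C=C\CC=P(c1ccccc1)(c1ccccc1)c1ccccc1 | intermediate
17 | tert-butyldimethyl{[(3S,5Z,8Z)-1-(trimethylsilyl)undeca-5,8-dien-1-yn-3-yl]oxy}silane | CC/C=C\C/C=C\C[C@H](O[Si](C)(C)C(C)(C)C)C#C[Si](C)(C)C | intermediate
18 | tert-butyldimethyl{[(3S,5Z,8Z)-undeca-5,8-dien-1-yn-3-yl]oxy}silane | CC/C=C\C/C=C\C[C@H](O[Si](C)(C)C(C)(C)C)C#C | intermediate
19 | (1R,2R)-2-[(2R)-8-oxooxocan-2-yl]cyclopropane-1-carbonyl chloride | ClC(=O)[C@@H]1C[C@H]1[C@H]1CCCCCC(=O)O1 | intermediate
20 | (8R)-8-[(1R,2R)-2-[(4S,6Z,9Z)-4-[(tert-butyldimethylsilyl)oxy]dodeca-6,9-dien-2-ynoyl]cyclopropyl]oxocan-2-one | CC/C=C\C/C=C\C[C@H](O[Si](C)(C)C(C)(C)C)C#CC(=O)[C@@H]1C[C@H]1[C@H]1CCCCCC(=O)O1 | intermediate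
21 | (8R)-8-[(1R,2R)-2-[(1S,4S,6Z,9Z)-4-[(tert-butyldimethylsilyl)oxy]-1-hydroxydodeca-6,9-dien-2-yn-1-yl]cyclopropyl]oxocan-2-one | CC/C=C\C/C=C\C[C@H](O[Si](C)(C)C(C)(C)C)C#C[C@@H](O)[C@@H]1C[C@H]1[C@H]1CCCCCC(=O)O1 | intermediate
22 | (8R)-8-[(1R,2R)-2-[(1S,2Z,4S,6Z,9Z)-4-[(tert-butyldimethylsilyl)oxy]-1-hydroxy-3-(triethoxysilyl)dodeca-2,6,9-trien-1-yl]cyclopropyl]oxocan-2-one | CC/C=C\C/C=C\C[C@H](O[Si](C)(C)C(C)(C)C)/C([Si](OCC)(OCC)OCC)=C/[C@@H](O)[C@@H]1C[C@H]1[C@H]1CCCCCC(=O)O1 | intermediate
23 | (8R)-8-[(1R,2R)-2-[(1R,2E,4S,6Z,9Z)-1,4-dihydroxydodeca-2,6,9-trien-1-yl]cyclopropyl]oxocan-2-one | CC/C=C\C/C=C\C[C@H](O)/C=C/[C@@H](O)[C@@H]1C[C@H]1[C@H]1CCCCCC(=O)O1 | target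

## Step count and least certain steps

Total step count: 14. Longest linear sequence: 8 steps (1, 2, 3, 4, 5, 12, 13, 14 from cycloheptanone; the side-chain branch 6, 7, 8, 10, 11, 12, 13, 14 is equally long).

**Step 2 (key step).** Three processes could interfere. The free C8 hydroxyl could take over the acyl group (translactonisation to a nine-membered ring). The 4-hydroxy ester could lactonise under the acid that accumulates. Oxidation of the seven-membered ketone could be slow enough for C7 to epimerise or for the C2 methylene to migrate in part. The fallback sets out from 3 and comes back at 4. The carbinol of 3 would be silylated (Et3SiOTf, 2,6-lutidine) to tert-butyl (4R)-4-[(1R)-2-oxocycloheptyl]-4-[(triethylsilyl)oxy]butanoate F1. Without a free hydroxyl F1 can be oxidised with the stronger buffered CF3CO3H (from (CF3CO)2O and urea·H2O2, Na2HPO4) to tert-butyl (4R)-4-[(2R)-8-oxooxocan-2-yl]-4-[(triethylsilyl)oxy]butanoate F2. HF·pyridine at 0 °C would then free the carbinol to give 4 directly before tosylation.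

**Step 1.** Self-condensation of the enolisable aldehyde through its own enamine, and lower diastereo- and enantioselection with the conformationally mobile seven-membered enamine than with cyclohexanone, are the likely problems. The fallback sets out from 1 and 2 and comes back at 3. The E-enol borinate of 1 (Cy2BCl, Et3N, Et2O, −78 °C) would be added to 2 and worked up oxidatively. This anti-selective but racemic aldol would give 3 together with its enantiomer, tert-butyl (4S)-4-hydroxy-4-[(1S)-2-oxocycloheptyl]butanoate F3. F3 would be removed by preparative chromatography on a chiral stationary phase.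

**Step 4.** Deprotonation may partition unfavourably between the lactone and the tert-butyl ester, the lactone enolate may fragment on warming, or base-induced elimination of the tosylate may compete with the three-membered ring closure. The fallback sets out from 3 and comes back at 6, and closes the cyclopropane before the ring expansion, on a substrate with one acidic site only. The steps would be:
- Ketalisation of 3 (Me3SiOCH2CH2OSiMe3, Me3SiOTf cat., −78 °C, then mild aqueous work-up) to tert-butyl (4R)-4-[(6R)-1,4-dioxaspiro[4.6]undecan-6-yl]-4-hydroxybutanoate F4.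
- Tosylation as in step 3 to tert-butyl (4R)-4-[(6R)-1,4-dioxaspiro[4.6]undecan-6-yl]-4-[(4-methylbenzenesulfonyl)oxy]butanoate F5.
- Ring closure with LiN(i-Pr)2 (1.1 equiv) to tert-butyl (1R,2S)-2-[(6R)-1,4-dioxaspiro[4.6]undecan-6-yl]cyclopropane-1-carboxylate F6.
- Mild deketalisation (pyridinium tosylate, wet acetone) to tert-butyl (1R,2S)-2-[(1R)-2-oxocycloheptyl]cyclopropane-1-carboxylate F7.
- Peracid oxidation of F7 as in step 2 to give 6.

**Step 14.** Ruthenium hydride species may isomerise the skipped diene or the propargylic alcohol, protodesilylation may be incomplete, or basic fluoride may open the lactone or let the C11 hydroxyl translactonise. The fallback sets out from 18 and 19 and comes back at 23, and avoids the alkyne reduction altogether. The steps would be: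
- Hydrostannation of 18 (Bu3SnH, PdCl2(PPh3)2) to tributyl[(1E,3S,5Z,8Z)-3-[(tert-butyldimethylsilyl)oxy]undeca-1,5,8-trien-1-yl]stannane F8.
- Stille acylation of F8 with 19 (Pd(PPh3)4, a zerovalent palladium catalyst) to the enone (8R)-8-[(1R,2R)-2-[(2E,4S,6Z,9Z)-4-[(tert-butyldimethylsilyl)oxy]dodeca-2,6,9-trienoyl]cyclopropyl]oxocan-2-one F9.
- Reduction with the methyl-CBS oxazaborolidine (the antipode that gives 11R) and catecholborane to (8R)-8-[(1R,2R)-2-[(1R,2E,4S,6Z,9Z)-4-[(tert-butyldimethylsilyl)oxy]-1-hydroxydodeca-2,6,9-trien-1-yl]cyclopropyl]oxocan-2-one F10. The alkenyl arm is expected to act as the larger group, as is usual for trans-enones.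
- Removal of the silyl ether with Bu4NF buffered with AcOH to give 23.

## Further compounds

F1 | step 2 | tert-butyl (4R)-4-[(1R)-2-oxocycloheptyl]-4-[(triethylsilyl)oxy]butanoate | CC(C)(C)OC(=O)CC[C@@H](O[Si](CC)(CC)CC)[C@H]1CCCCCC1=O
F2 | step 2 | tert-butyl (4R)-4-[(2R)-8-oxooxocan-2-yl]-4-[(triethylsilyl)oxy]butanoate | CC(C)(C)OC(=O)CC[C@@H](O[Si](CC)(CC)CC)[C@H]1CCCCCC(=O)O1
F3 | step 1 | tert-butyl (4S)-4-hydroxy-4-[(1S)-2-oxocycloheptyl]butanoate | CC(C)(C)OC(=O)CC[C@H](O)[C@@H]1CCCCCC1=O
F4 | step 4 | tert-butyl (4R)-4-[(6R)-1,4-dioxaspiro[4.6]undecan-6-yl]-4-hydroxybutanoate | CC(C)(C)OC(=O)CC[C@@H](O)[C@H]1CCCCCC12OCCO2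
F5 | step 4 | tert-butyl (4R)-4-[(6R)-1,4-dioxaspiro[4.6]undecan-6-yl]-4-[(4-methylbenzenesulfonyl)oxy]butanoate | CC(C)(C)OC(=O)CC[C@@H](OS(=O)(=O)c1ccc(C)cc1)[C@H]1CCCCCC12OCCO2
F6 | step 4 | tert-butyl (1R,2S)-2-[(6R)-1,4-dioxaspiro[4.6]undecan-6-yl]cyclopropane-1-carboxylate | CC(C)(C)OC(=O)[C@@H]1C[C@H]1[C@H]1CCCCCC12OCCO2
F7 | step 4 | tert-butyl (1R,2S)-2-[(1R)-2-oxocycloheptyl]cyclopropane-1-carboxylate | CC(C)(C)OC(=O)[C@@H]1C[C@H]1[C@H]1CCCCCC1=O
F8 | step 14 | tributyl[(1E,3S,5Z,8Z)-3-[(tert-butyldimethylsilyl)oxy]undeca-1,5,8-trien-1-yl]stannane | CC/C=C\C/C=C\C[C@H](O[Si](C)(C)C(C)(C)C)/C=C/[Sn](CCCC)(CCCC)CCCC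
F9 | step 14 | (8R)-8-[(1R,2R)-2-[(2E,4S,6Z,9Z)-4-[(tert-butyldimethylsilyl)oxy]dodeca-2,6,9-trienoyl]cyclopropyl]oxocan-2-one | CC/C=C\C/C=C\C[C@H](O[Si](C)(C)C(C)(C)C)/C=C/C(=O)[C@@H]1C[C@H]1[C@H]1CCCCCC(=O)O1
F10 | step 14 | (8R)-8-[(1R,2R)-2-[(1R,2E,4S,6Z,9Z)-4-[(tert-butyldimethylsilyl)oxy]-1-hydroxydodeca-2,6,9-trien-1-yl]cyclopropyl]oxocan-2-one | CC/C=C\C/C=C\C[C@H](O[Si](C)(C)C(C)(C)C)/C=C/[C@@H](O)[C@@H]1C[C@H]1[C@H]1CCCCCC(=O)O1
A1 | alternative 1 | (7R)-7-[(1R,2R)-2-{[(tert-butyldiphenylsilyl)oxy]methyl}cyclopropyl]-7-hydroxyheptanoic acid | CC(C)(C)[Si](OC[C@@H]1C[C@H]1[C@H](O)CCCCCC(=O)O)(c1ccccc1)c1ccccc1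
A2 | alternative 2 | tert-butyl (1S,2R)-2-[(1R)-2-oxocycloheptyl]cyclopropane-1-carboxylate | CC(C)(C)OC(=O)[C@H]1C[C@@H]1[C@H]1CCCCCC1=O
A3 | alternative 3 | (7Z,10R)-11-(benzyloxy)-10-[(methanesulfonyl)oxy]undec-7-enoic acid | OC(=O)CCCCC/C=C\C[C@@H](OS(C)(=O)=O)COCc1ccccc1
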